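**Retrosynthetic overview**
1. Target 23 ⇐ reagent-controlled epoxidation of the only unactivated olefin (C7=C8, Z) of macrocyclic tetraenolide 22. The oxirane is the last ring formed.
2. 22 ⇐ seco enal/enol triflate 20 by forming C1–C2 with reversed polarity: the keto carbon C1 of a β-keto ester becomes a β-(methoxycarbonyl)vinyl-chromium nucleophile and adds to the enal carbon C2. The 14-membered carbocycle closes first and the alkoxide lactonises to the butenolide in the same flask.
3. 20 ⇐ C12 trienal 10 + C5 diene 14 by a catalytic asymmetric vinylogous aldol (C13–C14, sets 13R), then acetylation, Z-enol triflation and unmasking of C2.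
4. 10 ⇐ nerol (C6–C13, carries the Z-olefin) + a propyne unit (C3–C5) + methyl (C18) and CH2OMe (C2) by carboalumination, then terminal allylic oxidation.

Assumptions: cembrane numbering is used (ring C1–C14; lactone C15, C16 and methyl C17). The target SMILES encodes a cis-oxirane (7S,8R; C6 and C9 on the same side), so a 7Z-olefin is carried throughout. The (S)-antipode of the chromium ligand in step 11 is taken to give Si-face delivery; its mirror image would be used, with nothing else changed, if a model coupling shows the opposite sense.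

**Step 1**
Reactants: 1 nerol, (2Z)-3,7-dimethylocta-2,6-dien-1-ol
Product: 2 neryl bromide, (2Z)-1-bromo-3,7-dimethylocta-2,6-diene
Conditions: PBr3 (0.4 equiv), pyridine (cat.), Et2O, −20 → 0 °C; used crude
Reagents that add atoms: phosphorus tribromide, BrP(Br)Br
Why: SN2 bromination of the primary allylic alcohol through its bromophosphite at low temperature keeps the 2Z geometry that later becomes the cis-oxirane.

**Step 2**
Reactants: 2 neryl bromide; 3 1-(trimethylsilyl)propyne
Product: 6 (5Z)-6,10-dimethylundeca-5,9-dien-1-yne, via 3-(trimethylsilyl)propargyllithium 4 (not isolated), via silylated enyne 5 (not isolated)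
Conditions: 3, n-BuLi, THF, −78 → −20 °C; 2, −78 → 0 °C; then MeOH, K2CO3, rt
Reagents that add atoms: none
Why: Propargylic lithiation, SN2 alkylation by the primary allylic bromide (C5–C6 bond) and protodesilylation in the same flask give the 1,5-enyne without touching the Z-olefin.

**Step 3**
Reactants: 6 (5Z)-6,10-dimethylundeca-5,9-dien-1-yne
Product: 8 (2E,6Z)-1-methoxy-3,7,11-trimethyldodeca-2,6,10-triene, via alkenyldimethylalane 7 (not isolated)
Conditions: AlMe3 (2.5 equiv), Cp2ZrCl2 (0.25 equiv), CH2Cl2, 0 °C → rt; then ClCH2OMe, 0 °C → rt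
Reagents that add atoms: trimethylaluminium, C[Al](C)C; chloromethyl methyl ether, COCCl
Why: Negishi zirconium-catalysed syn-carboalumination puts methyl on the internal carbon and aluminium on the terminus (E-olefin C3=C4), and the alkenylalane is alkylated with retention by the methoxymethyl cation equivalent.

**Step 4**
Reactants: 8 (2E,6Z)-1-methoxy-3,7,11-trimethyldodeca-2,6,10-triene
Product: 10 (2E,6Z,10E)-12-methoxy-2,6,10-trimethyldodeca-2,6,10-trienal, via allylic alcohol 9 (not isolated)
Conditions: SeO2 (0.3 equiv), t-BuOOH (2.5 equiv), salicylic acid (0.1 equiv), CH2Cl2, 0 °C → rt; then TEMPO (2,2,6,6-tetramethylpiperidin-1-oxyl, 0.1 equiv), PhI(OAc)2 (1.3 equiv), rt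
Reagents that add atoms: tert-butyl hydroperoxide, CC(C)(C)OO (oxygen source, relayed by catalytic selenium dioxide, O=[Se]=O)
Why: Selenium dioxide allylic oxidation (ene reaction, then 2,3-shift) attacks the E-methyl of the terminal, most electron-rich olefin, and the oxoammonium oxidation in the same flask converges alcohol and aldehyde on the E-enal.

**Step 5**
Reactants: 11 methyl 2-methyl-3-oxobutanoate
Product: 12 methyl 2-methyl-3-(trimethylsilyloxy)but-2-enoate (E/Z mixture)
Conditions: Me3SiCl, Et3N, pentane, rt; filter, distil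
Reagents that add atoms: chlorotrimethylsilane, C[Si](C)(C)Cl
Why: O-silylation of the β-keto ester enol gives the mono silyl enol ether.

**Step 6**
Reactants: 12 methyl 2-methyl-3-(trimethylsilyloxy)but-2-enoate
Product: 14 1-methoxy-2-methyl-1,3-bis(trimethylsilyloxy)buta-1,3-diene, via lithium dienolate 13 (not isolated)
Conditions: LiN(iPr)2, THF, −78 °C; Me3SiCl, −78 °C → rt
Reagents that add atoms: chlorotrimethylsilane, C[Si](C)(C)Cl
Why: γ-Deprotonation of the vinylogous ester and O-silylation give the 2-methyl Chan-type diene, a masked dianion of 11.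

**Step 7**
Reactants: 10 (2E,6Z,10E)-12-methoxy-2,6,10-trimethyldodeca-2,6,10-trienal; 14 1-methoxy-2-methyl-1,3-bis(trimethylsilyloxy)buta-1,3-diene
Product: 16 methyl (5R,6E,10Z,14E)-5-hydroxy-16-methoxy-2,6,10,14-tetramethyl-3-oxohexadeca-6,10,14-trienoate, via bis-silylated aldol adduct 15 (not isolated)
Conditions: Ti(OiPr)4 (10 mol%), (R)-1,1'-bi-2-naphthol (10 mol%), 4 Å MS, THF, −78 °C → rt; then CF3CO2H, aq. THF, −78 → 0 °C
Reagents that add atoms: none
Why: In this catalytic asymmetric vinylogous Mukaiyama aldol the (R)-binaphtholate titanium complex directs the diene terminus to the Re face of the enal (the sense known for this catalyst in allylation and aldol additions), which sets 13R; the α-carbon (future C15) is an inconsequential epimer mixture.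

**Step 8**
Reactants: 16 methyl (5R,6E,10Z,14E)-5-hydroxy-16-methoxy-2,6,10,14-tetramethyl-3-oxohexadeca-6,10,14-trienoate
Product: 17 methyl (5R,6E,10Z,14E)-5-acetoxy-16-methoxy-2,6,10,14-tetramethyl-3-oxohexadeca-6,10,14-trienoate
Conditions: Ac2O, pyridine, 4-(dimethylamino)pyridine (cat.), CH2Cl2, 0 °C
Reagents that add atoms: acetic anhydride, CC(=O)OC(C)=O
Why: Nucleophile-catalysed acylation installs the C13 acetate of the target before any base can close the δ-lactone; the stereocentre is untouched.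

**Step 9**
Reactants: 17 methyl (5R,6E,10Z,14E)-5-acetoxy-16-methoxy-2,6,10,14-tetramethyl-3-oxohexadeca-6,10,14-trienoate
Product: 19 methyl (2Z,5R,6E,10Z,14E)-5-acetoxy-16-methoxy-2,6,10,14-tetramethyl-3-(trifluoromethylsulfonyloxy)hexadeca-2,6,10,14-tetraenoate, via chelated sodium enolate 18 (not isolated)
Conditions: NaH (1.05 equiv), Et2O, 0 °C; Tf2O (1.1 equiv), −78 → 0 °C
Reagents that add atoms: trifluoromethanesulfonic anhydride, O=S(=O)(OS(=O)(=O)C(F)(F)F)C(F)(F)F
Why: Only the doubly activated C–H is removed, and the sodium-chelated enolate (enolate O cis to the ester) is O-sulfonylated to the Z-enol triflate, the geometry needed for lactonisation; the β-acetoxy group is not eliminated because no enolate forms toward C14.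

**Step 10**
Reactants: 19 methyl (2Z,5R,6E,10Z,14E)-5-acetoxy-16-methoxy-2,6,10,14-tetramethyl-3-(trifluoromethylsulfonyloxy)hexadeca-2,6,10,14-tetraenoate
Product: 20 methyl (2Z,5R,6E,10Z,14E)-5-acetoxy-2,6,10,14-tetramethyl-16-oxo-3-(trifluoromethylsulfonyloxy)hexadeca-2,6,10,14-tetraenoate
Conditions: DDQ (1.5 equiv), CH2Cl2/H2O 18:1, 0 °C → rt
Reagents that add atoms: water, O
Why: DDQ abstracts hydride from the CH2 of the 3,3-disubstituted allyl ether (the reaction that cleaves prenyl ethers), and water converts the oxocarbenium ion into the E-enal plus methanol; the acetoxy-bearing C13–H is far less hydridic.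

**Step 11**
Reactants: 20 methyl (2Z,5R,6E,10Z,14E)-5-acetoxy-2,6,10,14-tetramethyl-16-oxo-3-(trifluoromethylsulfonyloxy)hexadeca-2,6,10,14-tetraenoate
Product: 22 (2R,3E,7Z,11E,13R)-13-acetoxycembra-1(15),3,7,11-tetraen-16,2-olide, via macrocyclic hydroxy ester 21 (not isolated)
Conditions: CrCl2 (6 equiv), (S)-N-[2-(4-isopropyl-4,5-dihydrooxazol-2-yl)-6-methylphenyl]methanesulfonamide (6.6 equiv), Et3N (6.6 equiv), NiCl2(dmp) (0.3 equiv; dmp = 2,9-dimethyl-1,10-phenanthroline), LiCl (6 equiv), MeCN/THF 3:1, rt; 20 added over 12 h to 0.002 M; aq. potassium serinate work-up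
Reagents that add atoms: none
Why: Proposed new method: zerovalent nickel inserts into the electron-poor enol triflate and passes the alkenyl group to chromium with retention, so the former keto carbon C1 (an acceptor) becomes a β-(methoxycarbonyl)vinyl, homoenolate-type d3 nucleophile that adds to the enal carbon C2 (the other acceptor) on its Si face inside the chiral trivalent chromium sulfonamide complex, setting 2R, and the cis alkoxide then expels methoxide to form the butenolide; the closest known reactions are Nozaki–Hiyama–Kishi macrocyclisations, butenolide-forming Ni/Cr couplings of (Z)-β-halo- or β-triflyloxy-acrylates with aldehydes, and ligand-controlled asymmetric Ni/Cr couplings.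

**Step 12**
Reactants: 22 (2R,3E,7Z,11E,13R)-13-acetoxycembra-1(15),3,7,11-tetraen-16,2-olide
Product: 23 (2R,3E,7S,8R,11E,13R)-13-acetoxy-7,8-epoxycembra-1(15),3,11-trien-16,2-olide (target)
Conditions: 1,2:4,5-di-O-isopropylidene-β-L-erythro-2,3-hexodiulo-2,6-pyranose (0.3 equiv), Oxone (2KHSO5·KHSO4·K2SO4), K2CO3, Bu4NHSO4, MeCN/CH2(OMe)2/aq. Na2B4O7 buffer, pH 10.5, 0 °C
Reagents that add atoms: potassium peroxymonosulfate (Oxone), [K+].[O-]S(=O)(=O)OO
Why: In this Shi asymmetric epoxidation the electrophilic dioxirane takes the one olefin not deactivated by an allylic acyloxy group or conjugation (C7=C8), and the L-series ketone, which gives S at the CH terminus of trisubstituted olefins, delivers oxygen stereospecifically to the Z-olefin to give the cis (7S,8R) oxirane.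

**Compound list**
1 | nerol, (2Z)-3,7-dimethylocta-2,6-dien-1-ol | CC(C)=CCC/C(C)=C\CO | starting material
2 | neryl bromide, (2Z)-1-bromo-3,7-dimethylocta-2,6-diene | CC(C)=CCC/C(C)=C\CBr | intermediate
3 | 1-(trimethylsilyl)propyne | CC#C[Si](C)(C)C | starting material
4 | 3-(trimethylsilyl)prop-2-yn-1-yllithium | [Li]CC#C[Si](C)(C)C | intermediate (not isolated)
5 | [(5Z)-6,10-dimethylundeca-5,9-dien-1-yn-1-yl]trimethylsilane | CC(C)=CCC/C(C)=C\CCC#C[Si](C)(C)C | intermediate (not isolated)
6 | (5Z)-6,10-dimethylundeca-5,9-dien-1-yne | CC(C)=CCC/C(C)=C\CCC#C | intermediate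
7 | dimethyl[(1E,5Z)-2,6,10-trimethylundeca-1,5,9-trien-1-yl]alane | CC(C)=CCC/C(C)=C\CC/C(C)=C/[Al](C)C | intermediate (not isolated)
8 | (2E,6Z)-1-methoxy-3,7,11-trimethyldodeca-2,6,10-triene | CC(C)=CCC/C(C)=C\CC/C(C)=C/COC | intermediate
9 | (2E,6Z,10E)-12-methoxy-2,6,10-trimethyldodeca-2,6,10-trien-1-ol | OC/C(C)=C/CC/C(C)=C\CC/C(C)=C/COC | intermediate (not isolated)
10 | (2E,6Z,10E)-12-methoxy-2,6,10-trimethyldodeca-2,6,10-trienal | O=C/C(C)=C/CC/C(C)=C\CC/C(C)=C/COC | intermediate
11 | methyl 2-methyl-3-oxobutanoate | COC(=O)C(C)C(C)=O | starting material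
12 | methyl 2-methyl-3-(trimethylsilyloxy)but-2-enoate (E/Z mixture) | COC(=O)C(C)=C(C)O[Si](C)(C)C | intermediate
13 | lithium 1-methoxy-2-methyl-3-(trimethylsilyloxy)buta-1,3-dien-1-olate | C=C(O[Si](C)(C)C)C(C)=C(OC)O[Li] | intermediate (not isolated)
14 | 1-methoxy-2-methyl-1,3-bis(trimethylsilyloxy)buta-1,3-diene | C=C(O[Si](C)(C)C)C(C)=C(OC)O[Si](C)(C)C | intermediate
15 | methyl (5R,6E,10Z,14E)-16-methoxy-2,6,10,14-tetramethyl-3,5-bis(trimethylsilyloxy)hexadeca-2,6,10,14-tetraenoate | COC(=O)C(C)=C(O[Si](C)(C)C)C[C@@H](O[Si](C)(C)C)/C(C)=C/CC/C(C)=C\CC/C(C)=C/COC | intermediate (not isolated)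
16 | methyl (5R,6E,10Z,14E)-5-hydroxy-16-methoxy-2,6,10,14-tetramethyl-3-oxohexadeca-6,10,14-trienoate | COC(=O)C(C)C(=O)C[C@@H](O)/C(C)=C/CC/C(C)=C\CC/C(C)=C/COC | intermediate
17 | methyl (5R,6E,10Z,14E)-5-acetoxy-16-methoxy-2,6,10,14-tetramethyl-3-oxohexadeca-6,10,14-trienoate | COC(=O)C(C)C(=O)C[C@@H](OC(C)=O)/C(C)=C/CC/C(C)=C\CC/C(C)=C/COC | intermediate
18 | sodium (Z)-enolate of 17 | COC(=O)/C(C)=C(O[Na])/C[C@@H](OC(C)=O)/C(C)=C/CC/C(C)=C\CC/C(C)=C/COC | intermediate (not isolated)
19 | methyl (2Z,5R,6E,10Z,14E)-5-acetoxy-16-methoxy-2,6,10,14-tetramethyl-3-(trifluoromethylsulfonyloxy)hexadeca-2,6,10,14-tetraenoate | COC(=O)/C(C)=C(OS(=O)(=O)C(F)(F)F)/C[C@@H](OC(C)=O)/C(C)=C/CC/C(C)=C\CC/C(C)=C/COC | intermediate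
20 | methyl (2Z,5R,6E,10Z,14E)-5-acetoxy-2,6,10,14-tetramethyl-16-oxo-3-(trifluoromethylsulfonyloxy)hexadeca-2,6,10,14-tetraenoate | COC(=O)/C(C)=C(OS(=O)(=O)C(F)(F)F)/C[C@@H](OC(C)=O)/C(C)=C/CC/C(C)=C\CC/C(C)=C/C=O | intermediate
21 | methyl (2Z)-2-[(2R,3E,7Z,11E,13R)-13-acetoxy-2-hydroxy-4,8,12-trimethylcyclotetradeca-3,7,11-trien-1-ylidene]propanoate (formed as its trivalent chromium alkoxide, drawn as the alcohol) | COC(=O)/C(C)=C1/C[C@@H](OC(C)=O)/C(C)=C/CC/C(C)=C\CC/C(C)=C/[C@H]1O | intermediate (not isolated)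
22 | (2R,3E,7Z,11E,13R)-13-acetoxycembra-1(15),3,7,11-tetraen-16,2-olide | CC(=O)O[C@@H]1CC2=C(C)C(=O)O[C@@H]2/C=C(\C)CC/C=C(/C)CC/C=C/1C | intermediate
23 | (2R,3E,7S,8R,11E,13R)-13-acetoxy-7,8-epoxycembra-1(15),3,11-trien-16,2-olide | CC(=O)O[C@@H]1CC2=C(C)C(=O)O[C@@H]2/C=C(\C)CC[C@@H]2O[C@]2(C)CC/C=C/1C | target

**Count**
Total steps: 12. Longest linear sequence: 10 (steps 1–4 and 7–12 from nerol; steps 5–6 are a two-step side branch).

**Three steps most likely to fail**

Step 11 (ring closure). A tetrasubstituted alkenylchromium must find a hindered β,β-disubstituted enal at high dilution; simple reduction of the triflate, oligomers, or a C2 ratio dominated by the remote C13 centre are all possible. Fallback, setting out from 20 and rejoining at 22: replace the stoichiometric chromium closure by a boron-to-rhodium relay. Miyaura borylation of the enol triflate (B2pin2, PdCl2(PPh3)2, PPh3, KOPh, toluene, 50 °C) gives, with retention of geometry, methyl (2E,5R,6E,10Z,14E)-5-acetoxy-2,6,10,14-tetramethyl-16-oxo-3-(4,4,5,5-tetramethyl-1,3,2-dioxaborolan-2-yl)hexadeca-2,6,10,14-tetraenoate F1. Intramolecular 1,2-addition of the alkenylboronate to the enal ([Rh(OH)(cod)]2, chiral diene ligand, aq. KOH, dioxane, 0.003 M, 60 °C) then closes the ring, the alkoxide lactonises, and the product is 22. The same reversed-polarity C1–C2 bond is made, but catalytically and with a different metal and ligand set for controlling C2.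

Step 12 (epoxidation). The macrocycle may present one face of C7=C8 regardless of the catalyst, and the butenolide C2–H and the acetate see pH 10.5. Fallback, setting out from 19 and rejoining at 23: epoxidise before ring closure, where there is no conformational bias. The same L-series ketone and Oxone on 19 (C7=C8 is again the only unactivated olefin) give methyl (2Z,5R,6E,10R,11S,14E)-5-acetoxy-10,11-epoxy-16-methoxy-2,6,10,14-tetramethyl-3-(trifluoromethylsulfonyloxy)hexadeca-2,6,14-trienoate F2. DDQ in wet CH2Cl2 as in step 10 gives the corresponding epoxy enal, methyl (2Z,5R,6E,10R,11S,14E)-5-acetoxy-10,11-epoxy-2,6,10,14-tetramethyl-16-oxo-3-(trifluoromethylsulfonyloxy)hexadeca-2,6,14-trienoate F3. The nickel/chromium closure of step 11 applied to F3 then gives 23 directly.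

Step 7 (asymmetric vinylogous aldol). The 2-methylated diene and an α-branched enal may give low conversion or modest enantioselectivity. Fallback, setting out from 10 and rejoining at 16: a stoichiometric auxiliary acetate aldol followed by chain extension. The dilithium enolate of (R)-2-hydroxy-1,2,2-triphenylethyl acetate (LiN(iPr)2 2 equiv, THF, then MgBr2, −78 °C) adds to 10 to give (1R)-2-hydroxy-1,2,2-triphenylethyl (3R,4E,8Z,12E)-3-hydroxy-14-methoxy-4,8,12-trimethyltetradeca-4,8,12-trienoate F4. Transesterification (K2CO3, MeOH, rt, diol auxiliary recovered) gives methyl (3R,4E,8Z,12E)-3-hydroxy-14-methoxy-4,8,12-trimethyltetradeca-4,8,12-trienoate F5. Crossed Claisen condensation with the lithium enolate of methyl propanoate (3.5 equiv, THF, −78 → −20 °C) gives 16.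

**Further compounds**
F1 | step 11 | methyl (2E,5R,6E,10Z,14E)-5-acetoxy-2,6,10,14-tetramethyl-16-oxo-3-(4,4,5,5-tetramethyl-1,3,2-dioxaborolan-2-yl)hexadeca-2,6,10,14-tetraenoate | COC(=O)/C(C)=C(B1OC(C)(C)C(C)(C)O1)/C[C@@H](OC(C)=O)/C(C)=C/CC/C(C)=C\CC/C(C)=C/C=O
F2 | step 12 | methyl (2Z,5R,6E,10R,11S,14E)-5-acetoxy-10,11-epoxy-16-methoxy-2,6,10,14-tetramethyl-3-(trifluoromethylsulfonyloxy)hexadeca-2,6,14-trienoate | COC(=O)/C(C)=C(OS(=O)(=O)C(F)(F)F)/C[C@@H](OC(C)=O)/C(C)=C/CC[C@@]1(C)O[C@H]1CC/C(C)=C/COC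
F3 | step 12 | methyl (2Z,5R,6E,10R,11S,14E)-5-acetoxy-10,11-epoxy-2,6,10,14-tetramethyl-16-oxo-3-(trifluoromethylsulfonyloxy)hexadeca-2,6,14-trienoate | COC(=O)/C(C)=C(OS(=O)(=O)C(F)(F)F)/C[C@@H](OC(C)=O)/C(C)=C/CC[C@@]1(C)O[C@H]1CC/C(C)=C/C=O
F4 | step 7 | (1R)-2-hydroxy-1,2,2-triphenylethyl (3R,4E,8Z,12E)-3-hydroxy-14-methoxy-4,8,12-trimethyltetradeca-4,8,12-trienoate | O=C(C[C@@H](O)/C(C)=C/CC/C(C)=C\CC/C(C)=C/COC)O[C@H](c1ccccc1)C(O)(c1ccccc1)c1ccccc1
F5 | step 7 | methyl (3R,4E,8Z,12E)-3-hydroxy-14-methoxy-4,8,12-trimethyltetradeca-4,8,12-trienoate | COC(=O)C[C@@H](O)/C(C)=C/CC/C(C)=C\CC/C(C)=C/COC
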